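**Retrosynthetic overview**
1. Target ⇐ its tetra-MOM ether; one mild acid step removes all four aryl MOM groups.
2. Key disconnection, aryl–C(=O): the C2v-symmetric bis-MOM ether of 2-prenylresorcinol is lithiated at one of its two equivalent ortho C–H bonds (symmetry is broken here) and acylated by the acetonide (dioxolanone) of (R)-danshensu, which brings the stereocentre and releases the free α-OH.
3. Symmetric arene ⇐ resorcinol: MOM protection, then lithiation/prenylation at C2 on the symmetry axis, so prenyl regiochemistry is never an issue.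
4. Acyl donor ⇐ (R)-danshensu (chiral pool): dioxolanone formation, then MOM protection of the catechol.
5. Ring order: neither benzene ring is built (both come from the feedstocks); the only ring formed is the temporary dioxolanone (step 3), opened again in step 5.

Assumption: (R)-danshensu is bought as the free acid (the commercial sodium salt is acidified and extracted before use); the target stereocentre read from the SMILES is (R), the same as in danshensu.

**Route**

Step 1
Reactants: 1 resorcinol (benzene-1,3-diol)
Product: 2 1,3-bis(methoxymethoxy)benzene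
Conditions: MOMCl (2.5 equiv), i-Pr2NEt (3 equiv), CH2Cl2, 0 °C → rt
Reagents that add atoms: chloromethyl methyl ether (MOMCl), COCCl
Why: Base-mediated O-alkylation (MOM protection) of both phenols gives a C2v-symmetric bis-acetal whose OMOM groups direct both later metalations and come off under mild acid; no stereocentre is involved.

Step 2
Reactants: 2 1,3-bis(methoxymethoxy)benzene; 3 prenyl bromide (1-bromo-3-methylbut-2-ene)
Product: 5 1,3-bis(methoxymethoxy)-2-(3-methylbut-2-en-1-yl)benzene, via symmetric aryllithium 4 (not isolated)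
Conditions: n-BuLi (1.1 equiv), THF, 0 °C → rt, 1 h; CuBr·SMe2 (10 mol %), −78 °C; then 3 (1.2 equiv), −78 °C → rt
Reagents that add atoms: none
Why: Directed ortho-metalation occurs at C2 because that C–H is flanked by both OMOM groups, and copper-catalysed SN2 allylation of 4 with 3 places the prenyl group on the symmetry axis, so no regioisomer can arise; no stereocentre is involved.

Step 3
Reactants: 6 (R)-danshensu, (2R)-3-(3,4-dihydroxyphenyl)-2-hydroxypropanoic acid
Product: 7 (5R)-5-(3,4-dihydroxybenzyl)-2,2-dimethyl-1,3-dioxolan-4-one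
Conditions: 2,2-dimethoxypropane (5 equiv), acetone, CSA (5 mol %), rt, N2
Reagents that add atoms: 2,2-dimethoxypropane, COC(C)(C)OC
Why: Acid-catalysed transketalisation (1,3-dioxolan-4-one formation) closes the acetonide of the α-hydroxy acid far faster than the slowly forming catechol acetonide, masking OH and CO2H at once and activating the acyl group, and the (R) centre is retained because no bond to it is broken.

Step 4
Reactants: 7 (5R)-5-(3,4-dihydroxybenzyl)-2,2-dimethyl-1,3-dioxolan-4-one
Product: 8 (5R)-5-[3,4-bis(methoxymethoxy)benzyl]-2,2-dimethyl-1,3-dioxolan-4-one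
Conditions: MOMCl (3 equiv), i-Pr2NEt (4 equiv), CH2Cl2, 0 °C → rt
Reagents that add atoms: chloromethyl methyl ether (MOMCl), COCCl
Why: O-alkylation (MOM protection) of the two phenols with the very reactive MOMCl under a non-nucleophilic amine base outpaces any phenol attack on the dioxolanone, and i-Pr2NEt cannot remove the α-proton, so the (R) centre is untouched.

Step 5
Reactants: 5 1,3-bis(methoxymethoxy)-2-(3-methylbut-2-en-1-yl)benzene; 8 (5R)-5-[3,4-bis(methoxymethoxy)benzyl]-2,2-dimethyl-1,3-dioxolan-4-one
Product: 11 (2R)-1-[2,4-bis(methoxymethoxy)-3-(3-methylbut-2-en-1-yl)phenyl]-3-[3,4-bis(methoxymethoxy)phenyl]-2-hydroxypropan-1-one, via ring aryllithium 9 (not isolated), via lithium hemiketal alkoxide 10 (not isolated)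
Conditions: 5, n-BuLi (1.1 equiv), TMEDA (1.1 equiv), THF, 0 °C, 1 h; cannulate into 8 (0.9 equiv), THF, −78 °C, 30 min; AcOH in THF, −78 °C → rt
Reagents that add atoms: none
Why: Proposed new method: directed ortho-metalation of 5 at either of its two symmetry-equivalent ring C–H bonds ortho to OMOM breaks the C2v symmetry (key step) and gives 9, which should add once to the activated lactone-type carbonyl of 8 (nucleophilic acyl substitution) to give the non-enolisable hemiketal alkoxide 10, stable at −78 °C like a Weinreb chelate, so that protonation releases acetone and the free α-hydroxy ketone with the (R) centre carried over unchanged from 6; the closest known reaction types are the mono-addition of carbanions (ester enolates, Grignard reagents) to α-hydroxy-acid acetonides and the Weinreb ketone synthesis.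

Step 6
Reactants: 11 (2R)-1-[2,4-bis(methoxymethoxy)-3-(3-methylbut-2-en-1-yl)phenyl]-3-[3,4-bis(methoxymethoxy)phenyl]-2-hydroxypropan-1-one
Product: 12 (2R)-1-[2,4-dihydroxy-3-(3-methylbut-2-en-1-yl)phenyl]-3-(3,4-dihydroxyphenyl)-2-hydroxypropan-1-one (CNP0408242.1)
Conditions: 3 M aq HCl/MeOH (1:6), degassed, rt → 40 °C
Reagents that add atoms: none
Why: Acid-catalysed acetal exchange (methanolysis of the four aryl MOM ethers, the CH2 unit leaving as dimethoxymethane) at ≤40 °C is milder than what is needed to cyclise the prenyl group onto a neighbouring phenol or to enolise the hydrogen-bonded aryl ketone, so the prenyl group and the (R) centre survive.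

**Compound list**
1 | resorcinol (benzene-1,3-diol) | Oc1cccc(O)c1 | starting material
2 | 1,3-bis(methoxymethoxy)benzene | COCOc1cccc(OCOC)c1 | intermediate
3 | prenyl bromide (1-bromo-3-methylbut-2-ene) | CC(C)=CCBr | starting material
4 | [2,6-bis(methoxymethoxy)phenyl]lithium (not isolated) | [Li]c1c(OCOC)cccc1OCOC | intermediate
5 | 1,3-bis(methoxymethoxy)-2-(3-methylbut-2-en-1-yl)benzene | COCOc1cccc(OCOC)c1CC=C(C)C | intermediate
6 | (R)-danshensu, (2R)-3-(3,4-dihydroxyphenyl)-2-hydroxypropanoic acid | O=C(O)[C@H](O)Cc1ccc(O)c(O)c1 | starting material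
7 | (5R)-5-(3,4-dihydroxybenzyl)-2,2-dimethyl-1,3-dioxolan-4-one | CC1(C)OC(=O)[C@@H](Cc2ccc(O)c(O)c2)O1 | intermediate
8 | (5R)-5-[3,4-bis(methoxymethoxy)benzyl]-2,2-dimethyl-1,3-dioxolan-4-one | CC1(C)OC(=O)[C@@H](Cc2ccc(OCOC)c(OCOC)c2)O1 | intermediate
9 | [2,4-bis(methoxymethoxy)-3-(3-methylbut-2-en-1-yl)phenyl]lithium (not isolated) | [Li]c1ccc(OCOC)c(CC=C(C)C)c1OCOC | intermediate
10 | lithium (5R)-4-[2,4-bis(methoxymethoxy)-3-(3-methylbut-2-en-1-yl)phenyl]-5-[3,4-bis(methoxymethoxy)benzyl]-2,2-dimethyl-1,3-dioxolan-4-olate, C4 epimers (not isolated) | [Li]OC1(c2ccc(OCOC)c(CC=C(C)C)c2OCOC)OC(C)(C)O[C@@H]1Cc1ccc(OCOC)c(OCOC)c1 | intermediate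
11 | (2R)-1-[2,4-bis(methoxymethoxy)-3-(3-methylbut-2-en-1-yl)phenyl]-3-[3,4-bis(methoxymethoxy)phenyl]-2-hydroxypropan-1-one | COCOc1ccc(C(=O)[C@H](O)Cc2ccc(OCOC)c(OCOC)c2)c(OCOC)c1CC=C(C)C | intermediate
12 | (2R)-1-[2,4-dihydroxy-3-(3-methylbut-2-en-1-yl)phenyl]-3-(3,4-dihydroxyphenyl)-2-hydroxypropan-1-one | CC(C)=CCc1c(O)ccc(C(=O)[C@H](O)Cc2ccc(O)c(O)c2)c1O | target

**Totals**
Total step count: 6. Longest linear sequence: 4 steps (1 → 2 → 5 → 11 → 12, or equally 6 → 7 → 8 → 11 → 12).

**Three steps most likely to fail**

Step 5 (key coupling). The aryllithium may deprotonate 8 at C5 instead of adding (loss of material and ee), the adduct 10 may collapse early and take up a second aryl group, and some benzylic/allylic metalation of 5 is conceivable. The fallback sets out from 8 and returns at 11, replacing the dioxolanone acyl transfer by a Weinreb ketone synthesis. 8 is opened with MeNH(OMe)·HCl/i-PrMgCl (THF, −20 °C, acetone is lost) to the hydroxy Weinreb amide (2R)-3-[3,4-bis(methoxymethoxy)phenyl]-2-hydroxy-N-methoxy-N-methylpropanamide F1. One equivalent of i-PrMgCl (THF, −40 °C) converts it into its chloromagnesium alkoxide F2, in which the adjacent alkoxide suppresses α-deprotonation. Aryllithium 9 (made as in step 5) is then added at −78 → 0 °C to give the chelated tetrahedral adduct F3, which on aqueous NH4Cl quench loses N,O-dimethylhydroxylamine and gives 11.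

Step 6 (global deprotection). Protic acid may close the prenyl group onto the 2- or 4-hydroxyl (2,2-dimethylchroman) or racemise the ketol through the enediol. The fallback sets out from 11 and returns at 12, using a non-protic silyl exchange instead of Brønsted acid. TMSOTf/2,2′-bipyridyl (CH2Cl2, 0 °C → rt) converts the four aryl MOM ethers into aryl silyl ethers and silylates the free carbinol, giving the pentakis(trimethylsilyl) ether (2R)-1-[3-(3-methylbut-2-en-1-yl)-2,4-bis(trimethylsilyloxy)phenyl]-3-[3,4-bis(trimethylsilyloxy)phenyl]-2-(trimethylsilyloxy)propan-1-one F4. This is not isolated; it is hydrolysed in the work-up with wet THF/citric acid (pH about 5) to 12.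

Step 4 (MOM protection next to an activated ester). Free phenols in the presence of base and the acylating dioxolanone may give oligoesters, and the second MOM group may go on sluggishly. The fallback sets out from 6 and returns at 8, protecting the phenols before the acyl group is activated. 6 is esterified (MeOH, cat. H2SO4, rt) to methyl (2R)-3-(3,4-dihydroxyphenyl)-2-hydroxypropanoate F5. Phenol-selective alkylation (MOMCl, K2CO3, acetone, rt) gives methyl (2R)-3-[3,4-bis(methoxymethoxy)phenyl]-2-hydroxypropanoate F6. Saponification (LiOH, THF/H2O, 0 °C) gives (2R)-3-[3,4-bis(methoxymethoxy)phenyl]-2-hydroxypropanoic acid F7. Ring closure with 2-methoxypropene and cat. PPTS (CH2Cl2, 0 °C), mild enough to leave the aryl MOM ethers intact, gives 8.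

**Further compounds**
F1 | step 5 | (2R)-3-[3,4-bis(methoxymethoxy)phenyl]-2-hydroxy-N-methoxy-N-methylpropanamide | CON(C)C(=O)[C@H](O)Cc1ccc(OCOC)c(OCOC)c1
F2 | step 5 | chloromagnesium alkoxide of F1 (not isolated) | CON(C)C(=O)[C@H](O[Mg]Cl)Cc1ccc(OCOC)c(OCOC)c1
F3 | step 5 | chelated tetrahedral adduct of 9 and F2 (not isolated) | CON(C)C(O[Li])(c1ccc(OCOC)c(CC=C(C)C)c1OCOC)[C@H](O[Mg]Cl)Cc1ccc(OCOC)c(OCOC)c1
F4 | step 6 | (2R)-1-[3-(3-methylbut-2-en-1-yl)-2,4-bis(trimethylsilyloxy)phenyl]-3-[3,4-bis(trimethylsilyloxy)phenyl]-2-(trimethylsilyloxy)propan-1-one | CC(C)=CCc1c(O[Si](C)(C)C)ccc(C(=O)[C@H](O[Si](C)(C)C)Cc2ccc(O[Si](C)(C)C)c(O[Si](C)(C)C)c2)c1O[Si](C)(C)C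
F5 | step 4 | methyl (2R)-3-(3,4-dihydroxyphenyl)-2-hydroxypropanoate | COC(=O)[C@H](O)Cc1ccc(O)c(O)c1
F6 | step 4 | methyl (2R)-3-[3,4-bis(methoxymethoxy)phenyl]-2-hydroxypropanoate | COC(=O)[C@H](O)Cc1ccc(OCOC)c(OCOC)c1
F7 | step 4 | (2R)-3-[3,4-bis(methoxymethoxy)phenyl]-2-hydroxypropanoic acid | O=C(O)[C@H](O)Cc1ccc(OCOC)c(OCOC)c1
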